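**Retrosynthetic overview**
- Target ⇐ hydrolysis of two catechol acetonides ⇐ axial C4 alcohol ⇐ bulky-hydride reduction of a cis-2,6-disubstituted oxan-4-one.
- Oxan-4-one ⇐ enantioselective ring expansion: the C=O of a 3-arylpropanal is inserted into the C2–C3 bond of a prochiral 3-arylcyclobutanone (four-membered carbocycle → six-membered oxacycle; sets C2 and C6).
- 3-Arylcyclobutanone ⇐ decarboxylative arylation of 3-oxocyclobutanecarboxylic acid with the ring A bromide; the ring A methoxy group ⇐ C–H borylation/methoxylation.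
- 3-Arylpropanal (ring B) ⇐ Heck reaction of the same parent aryl bromide with allyl alcohol; the bromide ⇐ bromination of catechol acetonide.
- Ring order: both benzene rings and the cyclobutanone ring are bought; the oxane is the only ring made, by enlarging the cyclobutanone.

Assumption: the sense of induction of the new catalyst in step 5 must be found by experiment; it is taken here that the (S,S)-catalyst gives (2S,6S)-9, and the (R,R)-catalyst is used if the sense is the reverse.

**Step 1**
Reactants: 1 2,2-dimethyl-1,3-benzodioxole (catechol acetonide)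
Product: 2 5-bromo-2,2-dimethyl-1,3-benzodioxole
Conditions: NBS (1.05 equiv), MeCN, 0 °C to rt
Reagents that add atoms: N-bromosuccinimide, O=C1CCC(=O)N1Br
Why: Electrophilic aromatic bromination; each ring oxygen activates its para carbon, the two para sites are equivalent and the ortho sites are less reactive, so mono-bromination gives the 5-bromide.

**Step 2**
Reactants: 2 5-bromo-2,2-dimethyl-1,3-benzodioxole; 3 prop-2-en-1-ol (allyl alcohol)
Product: 4 3-(2,2-dimethyl-1,3-benzodioxol-5-yl)propanal
Conditions: Pd(OAc)2 (3 mol%), Bu4NCl, NaHCO3, DMF, 90 °C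
Reagents that add atoms: none
Why: Heck reaction with allyl alcohol (Jeffery conditions); the aryl group adds to the terminal alkene carbon, β-hydride elimination toward the carbinol carbon gives an enol that tautomerises to the saturated aldehyde, and no stereocenter is formed.

**Step 3**
Reactants: 2 5-bromo-2,2-dimethyl-1,3-benzodioxole
Product: 6 6-bromo-4-methoxy-2,2-dimethyl-1,3-benzodioxole, via aryl pinacol boronate 5 (not isolated)
Conditions: [Ir(OMe)(cod)]2 (1.5 mol%), dtbbpy (3 mol%), B2pin2 (1.0 equiv), THF, 80 °C; evaporate; then Cu(OAc)2 (20 mol%), DMAP (40 mol%), MeOH, 4 Å MS, O2 (1 atm), 50 °C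
Reagents that add atoms: methanol, CO; bis(pinacolato)diboron, CC1(C)OB(OC1(C)C)B1OC(C)(C)C(C)(C)O1 (its boryl group is present in 5 only)
Why: Iridium-catalysed C–H borylation followed by Chan–Lam-type oxidative C–O coupling with methanol; C7–H is the only C–H without a bromine neighbour and is activated by the adjacent ring oxygen (C4–H is flanked on both sides, C6–H is ortho to Br), so the methoxy group ends up next to the dioxole oxygens and meta to bromine.

**Step 4**
Reactants: 6 6-bromo-4-methoxy-2,2-dimethyl-1,3-benzodioxole; 7 3-oxocyclobutane-1-carboxylic acid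
Product: 8 3-(7-methoxy-2,2-dimethyl-1,3-benzodioxol-5-yl)cyclobutan-1-one
Conditions: Ir[dF(CF3)ppy]2(dtbbpy)PF6 (1 mol%), NiCl2·glyme (10 mol%), dtbbpy (15 mol%), Cs2CO3 (1.5 equiv), 7 (1.5 equiv), DMSO, blue LEDs, rt
Reagents that add atoms: none
Why: Nickel/photoredox decarboxylative C(sp3)–C(sp2) cross-coupling; the photocatalyst oxidises the caesium carboxylate, loss of CO2 gives the 3-oxocyclobutyl radical, and nickel joins it to the aryl bromide; the product is achiral because C3 lies on a mirror plane.

**Step 5**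
Reactants: 8 3-(7-methoxy-2,2-dimethyl-1,3-benzodioxol-5-yl)cyclobutan-1-one; 4 3-(2,2-dimethyl-1,3-benzodioxol-5-yl)propanal
Product: 9 (2S,6S)-2-(7-methoxy-2,2-dimethyl-1,3-benzodioxol-5-yl)-6-[2-(2,2-dimethyl-1,3-benzodioxol-5-yl)ethyl]oxan-4-one (2,6-cis)
Conditions: (S,S)-IDPi (5 mol%; confined imidodiphosphorimidate Brønsted acid from two (S)-BINOL units with 3,3′-bis[3,5-bis(trifluoromethyl)phenyl] groups and N-triflyl groups), 4 (1.3 equiv), CHCl3, 5 Å MS, −40 °C
Reagents that add atoms: none
Why: Proposed new method: catalytic enantioselective ring expansion of a donor-substituted cyclobutanone by aldehyde C=O insertion (stepwise ionic formal [4+2], not pericyclic), in which the strong chiral acid activates the ketone of 8, ring strain and the para-oxygenated aryl group allow the aldehyde oxygen to open the benzylic C3–C2 bond to an enol tethered to an aryl-stabilised oxocarbenium ion held as a chiral ion pair, and six-ring closure of enol onto oxocarbenium through a chair with both substituents equatorial gives the 2,6-cis ketone while the confined anion selects one of the two enantiotopic ring bonds of prochiral 8 and so sets C2 and C6 together (C2 can re-ionise but returns to cis, C6 is fixed by the C–C bond formation); the closest known reactions are the racemic BF3-mediated ring expansion of 3-alkoxycyclobutanones with aldehydes, Lewis-acid [4+2] annulations of donor–acceptor cyclobutanes with aldehydes, and asymmetric Prins cyclisations with the same acid class.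

**Step 6**
Reactants: 9 (2S,6S)-oxan-4-one described in step 5
Product: 10 (2S,4S,6S)-2-(7-methoxy-2,2-dimethyl-1,3-benzodioxol-5-yl)-6-[2-(2,2-dimethyl-1,3-benzodioxol-5-yl)ethyl]oxan-4-ol (2,6-cis, 4-OH axial and trans to both)
Conditions: LiBH(s-Bu)3 (L-Selectride, 1.3 equiv), THF, −78 °C; then H2O
Reagents that add atoms: none
Why: Diastereoselective ketone reduction; 9 sits in a chair with both substituents equatorial, the bulky trialkylborohydride attacks along the equatorial trajectory and gives the axial (4S) alcohol, as is general for cis-2,6-disubstituted oxan-4-ones.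

**Step 7**
Reactants: 10 (2S,4S,6S)-oxan-4-ol described in step 6
Product: 11 5-[(2S,4S,6S)-6-[2-(3,4-dihydroxyphenyl)ethyl]-4-hydroxyoxan-2-yl]-3-methoxybenzene-1,2-diol (target)
Conditions: TFA/H2O (9:1), CH2Cl2, 0 °C to rt, argon
Reagents that add atoms: none
Why: Acid hydrolysis of the two catechol isopropylidene ketals; the aryl methyl ether, the secondary alcohol and C4/C6 are untouched, and any reversible ionisation of the benzylic C2–O bond re-closes to the thermodynamically preferred diequatorial 2,6-cis ring.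

**Compound list**
1 | 2,2-dimethyl-1,3-benzodioxole (catechol acetonide) | CC1(C)Oc2ccccc2O1 | starting material
2 | 5-bromo-2,2-dimethyl-1,3-benzodioxole | CC1(C)Oc2ccc(Br)cc2O1 | intermediate
3 | prop-2-en-1-ol (allyl alcohol) | C=CCO | starting material
4 | 3-(2,2-dimethyl-1,3-benzodioxol-5-yl)propanal | O=CCCc1ccc2OC(C)(C)Oc2c1 | intermediate
5 | 2-(6-bromo-2,2-dimethyl-1,3-benzodioxol-4-yl)-4,4,5,5-tetramethyl-1,3,2-dioxaborolane | CC1(C)Oc2cc(Br)cc(B3OC(C)(C)C(C)(C)O3)c2O1 | intermediate
6 | 6-bromo-4-methoxy-2,2-dimethyl-1,3-benzodioxole | COc1cc(Br)cc2OC(C)(C)Oc12 | intermediate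
7 | 3-oxocyclobutane-1-carboxylic acid | O=C1CC(C1)C(O)=O | starting material
8 | 3-(7-methoxy-2,2-dimethyl-1,3-benzodioxol-5-yl)cyclobutan-1-one (achiral) | COc1cc(C2CC(=O)C2)cc2OC(C)(C)Oc12 | intermediate
9 | (2S,6S)-2-(7-methoxy-2,2-dimethyl-1,3-benzodioxol-5-yl)-6-[2-(2,2-dimethyl-1,3-benzodioxol-5-yl)ethyl]oxan-4-one | COc1cc([C@@H]2CC(=O)C[C@H](CCc3ccc4OC(C)(C)Oc4c3)O2)cc2OC(C)(C)Oc12 | intermediate
10 | (2S,4S,6S)-2-(7-methoxy-2,2-dimethyl-1,3-benzodioxol-5-yl)-6-[2-(2,2-dimethyl-1,3-benzodioxol-5-yl)ethyl]oxan-4-ol | COc1cc([C@@H]2C[C@@H](O)C[C@H](CCc3ccc4OC(C)(C)Oc4c3)O2)cc2OC(C)(C)Oc12 | intermediate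
11 | 5-[(2S,4S,6S)-6-[2-(3,4-dihydroxyphenyl)ethyl]-4-hydroxyoxan-2-yl]-3-methoxybenzene-1,2-diol | COc1cc([C@@H]2C[C@@H](O)C[C@H](CCc3ccc(O)c(O)c3)O2)cc(O)c1O | target

**Step count**
Total steps: 7. Longest linear sequence: 6 (steps 1, 3, 4, 5, 6, 7); step 2 is the side branch.

**Three steps most likely to fail**

Step 5 (the proposed ring expansion). It may stall at ring-opened enone, give low enantioselectivity, or lose the aldehyde to self-condensation. The fallback uses known chemistry, sets out from 4 and 6 and comes back at 9.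
- Aldehyde 4 is allylated with (Ipc)2B(allyl) of the (−)-α-pinene series (the antipode that gives (S)-carbinols from unbranched aliphatic aldehydes; Et2O, −78 °C, then NaOH/H2O2) to give (3S)-1-(2,2-dimethyl-1,3-benzodioxol-5-yl)hex-5-en-3-ol F4.
- Bromide 6 is converted by n-BuLi (THF, −78 °C) and DMF into 7-methoxy-2,2-dimethyl-1,3-benzodioxole-5-carbaldehyde F5.
- Prins cyclisation of the two with O3ReOSiPh3 (5 mol%, CH2Cl2, rt) gives the all-equatorial (2S,4R,6S)-2-(7-methoxy-2,2-dimethyl-1,3-benzodioxol-5-yl)-6-[2-(2,2-dimethyl-1,3-benzodioxol-5-yl)ethyl]oxan-4-ol F6.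
- Dess–Martin periodinane oxidises it to ketone 9, and steps 6 and 7 follow unchanged.

Step 4 (decarboxylative arylation). The electron-rich bromide may couple poorly, or the acid may simply lose CO2 and be reduced. The fallback sets out from 6 and comes back at 8.
- Suzuki coupling with CH2=CHBF3K (PdCl2(dppf), Cs2CO3, THF/H2O, 80 °C) gives 6-ethenyl-4-methoxy-2,2-dimethyl-1,3-benzodioxole F2.
- Cycloaddition with dichloroketene (Cl3CCOCl, Zn(Cu), Et2O) gives racemic 2,2-dichloro-3-(7-methoxy-2,2-dimethyl-1,3-benzodioxol-5-yl)cyclobutan-1-one F3.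
- Zinc in acetic acid removes both chlorines to give 8.

Step 3 (one-pot borylation/methoxylation). The copper-mediated C–O coupling of the hindered, ortho-oxygenated boronate may give protodeboronation. The fallback sets out from 2 (through the same boronate 5) and comes back at 6.
- After the borylation the crude boronate is oxidised with H2O2/NaOH (THF/H2O, 0 °C; boron-to-oxygen migration) to 6-bromo-2,2-dimethyl-1,3-benzodioxol-4-ol F1.
- The phenol is O-methylated with MeI/K2CO3 in acetone to give 6.

**Further compounds**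
F1 | step 3 | 6-bromo-2,2-dimethyl-1,3-benzodioxol-4-ol | Oc1cc(Br)cc2OC(C)(C)Oc12
F2 | step 4 | 6-ethenyl-4-methoxy-2,2-dimethyl-1,3-benzodioxole | COc1cc(C=C)cc2OC(C)(C)Oc12
F3 | step 4 | 2,2-dichloro-3-(7-methoxy-2,2-dimethyl-1,3-benzodioxol-5-yl)cyclobutan-1-one (racemic) | COc1cc(C2CC(=O)C2(Cl)Cl)cc2OC(C)(C)Oc12
F4 | step 5 | (3S)-1-(2,2-dimethyl-1,3-benzodioxol-5-yl)hex-5-en-3-ol | C=CC[C@H](CCc1ccc2OC(C)(C)Oc2c1)O
F5 | step 5 | 7-methoxy-2,2-dimethyl-1,3-benzodioxole-5-carbaldehyde | COc1cc(C=O)cc2OC(C)(C)Oc12
F6 | step 5 | (2S,4R,6S)-2-(7-methoxy-2,2-dimethyl-1,3-benzodioxol-5-yl)-6-[2-(2,2-dimethyl-1,3-benzodioxol-5-yl)ethyl]oxan-4-ol | COc1cc([C@@H]2C[C@H](O)C[C@H](CCc3ccc4OC(C)(C)Oc4c3)O2)cc2OC(C)(C)Oc12
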